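**Retrosynthetic overview**
1. The (E)-enyne is made last from a C4 aldehyde: Takai iodo-olefination, Sonogashira coupling, desilylation.
2. Ring A (tetrahydrofuran, O bridging C6 and C9) and the C10–Br bond come from a 5-exo bromoetherification of a (Z)-oxocene diol; C12–Br comes from an invertive bromination of the C12 alcohol.
3. Ring B (oxocene, O bridging C7 and C13) is closed by ring-closing metathesis at C9=C10.
4. The C7–O–C13 ether bond and the C13 centre come from a new catalyst-controlled copper-carbene O–H insertion of ethyl 2-diazobutanoate into the C7 alcohol; C12 follows by chelation-controlled allylation.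
5. C6 comes from (R)-butane-1,2,4-triol and C7 from a Brown allylation; ring order: temporary 1,3-dioxane, then ring B, then ring A.

Assumption: the target is taken exactly as drawn, (6R,7S,9S,10S,12S,13R,3E) with chain numbering C1 (alkyne CH) to C15 (ethyl CH3), which has an α,α'-trans oxocane; reagents without a number are commercial.

**Step 1**
Reactants: 1 (R)-butane-1,2,4-triol
Product: 2 [(2R,4R)-2-phenyl-1,3-dioxan-4-yl]methanol
Conditions: PhCH(OMe)2, camphorsulfonic acid (cat.), CH2Cl2, rt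
Reagents that add atoms: benzaldehyde dimethyl acetal, COC(OC)c1ccccc1
Why: Acid-catalysed transacetalisation under thermodynamic control gives the six-membered 2,4-O-benzylidene acetal with phenyl and CH2OH both equatorial (cis), which fixes the acetal carbon as R and leaves only the primary C7 hydroxyl free, while C6 is taken unchanged from the chiral pool.

**Step 2**
Reactants: 2 [(2R,4R)-2-phenyl-1,3-dioxan-4-yl]methanol
Product: 3 (2R,4R)-2-phenyl-1,3-dioxane-4-carbaldehyde
Conditions: Dess–Martin periodinane, CH2Cl2, 0 °C to rt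
Reagents that add atoms: none
Why: Dess–Martin oxidation of the primary alcohol is near-neutral, so the α-alkoxy aldehyde forms without epimerising C6 and the acetal survives.

**Step 3**
Reactants: 3 (2R,4R)-2-phenyl-1,3-dioxane-4-carbaldehyde
Product: 5 (1S)-1-[(2R,4R)-2-phenyl-1,3-dioxan-4-yl]but-3-en-1-ol, via diisopinocampheylborinate ester 4 (not isolated)
Conditions: (−)-Ipc2B(allyl), Et2O, −78 °C; then NaOH, H2O2, 0 °C to rt
Reagents that add atoms: (−)-B-allyldiisopinocampheylborane, C=CCB([C@@H]1C[C@@H]2C[C@H]([C@H]1C)C2(C)C)[C@@H]1C[C@@H]2C[C@H]([C@H]1C)C2(C)C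
Why: Brown asymmetric allylboration through a chair six-membered transition state delivers allyl to the Si face of the aldehyde, which is also the Felkin-preferred face of this α-alkoxy aldehyde (matched pair), so C7 is set S (anti to the C6 oxygen) before oxidative work-up cleaves the borinate.

**Step 4**
Reactants: 6 ethyl 2-ethyl-3-oxobutanoate
Product: 7 ethyl 2-diazobutanoate
Conditions: 4-acetamidobenzenesulfonyl azide, DBU, MeCN, 0 °C to rt
Reagents that add atoms: 4-acetamidobenzenesulfonyl azide, CC(=O)Nc1ccc(cc1)S(=O)(=O)N=[N+]=[N-]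
Why: Deacylative Regitz diazo transfer: the enolate takes up the terminal nitrogens of the azide and the acetyl group leaves on the sulfonamide nitrogen, giving the α-alkyl diazo ester.

**Step 5**
Reactants: 5 (1S)-1-[(2R,4R)-2-phenyl-1,3-dioxan-4-yl]but-3-en-1-ol; 7 ethyl 2-diazobutanoate
Product: 8 ethyl (2R)-2-{[(1S)-1-[(2R,4R)-2-phenyl-1,3-dioxan-4-yl]but-3-en-1-yl]oxy}butanoate
Conditions: 7 (1.5 equiv, added over 4 h), Cu(MeCN)4PF6 (5 mol %), (Sa,S,S)-Ph-SpiroBOX (6 mol %), NaB[3,5-(CF3)2C6H3]4 (6 mol %), 4 Å MS, CH2Cl2, 25 °C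
Reagents that add atoms: none
Why: Proposed new method: the monovalent copper carbene formed from 7 is attacked by the hindered secondary hydroxyl of 5 to give a copper-bound oxonium ylide (copper enolate), and the stereo-determining 1,2-proton shift takes place inside the chiral spiro-bis(oxazoline) pocket, so the catalyst rather than the remote C7/C6 centres sets C13 as R while forming the C7–O–C13 bond in one step; copper is chosen because it suppresses the 1,2-hydride shift of the ethyl-substituted carbene and because O–H insertion outruns cyclopropanation of the terminal alkene; the closest known reaction type is the Cu(MeCN)4PF6/spiro-bis(oxazoline)-catalysed enantioselective carbene O–H insertion of α-diazo esters into water, phenols and simple achiral alcohols, not yet shown as a catalyst-controlled diastereoselective insertion into a complex chiral secondary alcohol.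

**Step 6**
Reactants: 8 ethyl (2R)-2-{[(1S)-1-[(2R,4R)-2-phenyl-1,3-dioxan-4-yl]but-3-en-1-yl]oxy}butanoate
Product: 9 (2R)-2-{[(1S)-1-[(2R,4R)-2-phenyl-1,3-dioxan-4-yl]but-3-en-1-yl]oxy}butanal
Conditions: i-Bu2AlH, CH2Cl2, −78 °C
Reagents that add atoms: none
Why: Partial ester reduction with i-Bu2AlH stops at the tetrahedral aluminium hemiacetal at −78 °C and releases the α-alkoxy aldehyde on work-up without enolising C13; the aldehyde is used at once.

**Step 7**
Reactants: 9 (2R)-2-{[(1S)-1-[(2R,4R)-2-phenyl-1,3-dioxan-4-yl]but-3-en-1-yl]oxy}butanal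
Product: 10 (3R,4R)-3-{[(1S)-1-[(2R,4R)-2-phenyl-1,3-dioxan-4-yl]but-3-en-1-yl]oxy}hept-6-en-4-ol
Conditions: allylSnBu3, MgBr2·OEt2, CH2Cl2, −78 to −20 °C
Reagents that add atoms: allyltributylstannane, C=CC[Sn](CCCC)(CCCC)CCCC
Why: Keck chelation-controlled allylation: MgBr2 bridges the aldehyde and ether oxygens in a five-membered chelate and the stannane attacks the face opposite the C13 ethyl group, giving the syn (12R,13R) alcohol.

**Step 8**
Reactants: 10 (3R,4R)-3-{[(1S)-1-[(2R,4R)-2-phenyl-1,3-dioxan-4-yl]but-3-en-1-yl]oxy}hept-6-en-4-ol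
Product: 11 (2S,4Z,7R,8R)-8-ethyl-2-[(2R,4R)-2-phenyl-1,3-dioxan-4-yl]-3,6,7,8-tetrahydro-2H-oxocin-7-ol
Conditions: second-generation Grubbs catalyst RuCl2(=CHPh)(PCy3)(SIMes) (5 mol %), CH2Cl2 (2 mM), 40 °C
Reagents that add atoms: none
Why: Ring-closing metathesis forms C9=C10 because the gauche O–C–C–O units at C6–C7 and C12–C13 pre-organise the diene for medium-ring closure, and the eight-membered ring enforces the Z olefin.

**Step 9**
Reactants: 11 (2S,4Z,7R,8R)-8-ethyl-2-[(2R,4R)-2-phenyl-1,3-dioxan-4-yl]-3,6,7,8-tetrahydro-2H-oxocin-7-ol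
Product: 12 (2R,4R)-4-[(2S,4Z,7S,8R)-7-bromo-8-ethyl-3,6,7,8-tetrahydro-2H-oxocin-2-yl]-2-phenyl-1,3-dioxane
Conditions: CBr4, P(n-C8H17)3, toluene, 70 °C
Reagents that add atoms: carbon tetrabromide, BrC(Br)(Br)Br
Why: Appel-type bromination through the alkoxyphosphonium salt proceeds by SN2 inversion, turning the 12R alcohol into the 12S bromide as in the classical end game for laurencin-type oxocenes.

**Step 10**
Reactants: 12 (2R,4R)-4-[(2S,4Z,7S,8R)-7-bromo-8-ethyl-3,6,7,8-tetrahydro-2H-oxocin-2-yl]-2-phenyl-1,3-dioxane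
Product: 13 (1R)-1-[(2S,4Z,7S,8R)-7-bromo-8-ethyl-3,6,7,8-tetrahydro-2H-oxocin-2-yl]propane-1,3-diol
Conditions: AcOH/H2O (4:1), 50 °C
Reagents that add atoms: none
Why: Mild acid hydrolysis of the benzylidene acetal frees the C6 and C4 hydroxyls without touching the secondary bromide or the ring olefin.

**Step 11**
Reactants: 13 (1R)-1-[(2S,4Z,7S,8R)-7-bromo-8-ethyl-3,6,7,8-tetrahydro-2H-oxocin-2-yl]propane-1,3-diol
Product: 14 2-[(1S,3R,4S,6S,7S,9R)-4,6-dibromo-3-ethyl-2,8-dioxabicyclo[5.2.1]decan-9-yl]ethan-1-ol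
Conditions: N-bromosuccinimide, MeCN, 0 °C, dark
Reagents that add atoms: N-bromosuccinimide, O=C1CCC(=O)N1Br
Why: 5-exo bromoetherification closes ring A: the C6 hydroxyl can reach C9 only on the ring face that carries C6 and the bromonium ion opens anti, so C9 (S) and C10 (S) are dictated by C7 and the Z geometry, while the primary C4 hydroxyl would have to close an oxepane and does not compete.

**Step 12**
Reactants: 14 2-[(1S,3R,4S,6S,7S,9R)-4,6-dibromo-3-ethyl-2,8-dioxabicyclo[5.2.1]decan-9-yl]ethan-1-ol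
Product: 15 2-[(1S,3R,4S,6S,7S,9R)-4,6-dibromo-3-ethyl-2,8-dioxabicyclo[5.2.1]decan-9-yl]acetaldehyde
Conditions: Dess–Martin periodinane, CH2Cl2, 0 °C to rt
Reagents that add atoms: none
Why: Dess–Martin oxidation gives the β-alkoxy aldehyde under non-basic conditions, avoiding β-elimination of the ring oxygen and loss of HBr.

**Step 13**
Reactants: 15 2-[(1S,3R,4S,6S,7S,9R)-4,6-dibromo-3-ethyl-2,8-dioxabicyclo[5.2.1]decan-9-yl]acetaldehyde
Product: 16 (1S,3R,4S,6S,7S,9R)-4,6-dibromo-3-ethyl-9-[(2E)-3-iodoprop-2-en-1-yl]-2,8-dioxabicyclo[5.2.1]decane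
Conditions: CHI3, CrCl2, THF/1,4-dioxane (1:6), 0 °C to rt
Reagents that add atoms: iodoform, IC(I)I
Why: Takai olefination with the geminal dichromium reagent gives the (E)-vinyl iodide selectively, and divalent chromium does not reduce unactivated secondary alkyl bromides under these conditions.

**Step 14**
Reactants: 16 (1S,3R,4S,6S,7S,9R)-4,6-dibromo-3-ethyl-9-[(2E)-3-iodoprop-2-en-1-yl]-2,8-dioxabicyclo[5.2.1]decane
Product: 17 (1S,3R,4S,6S,7S,9R)-4,6-dibromo-3-ethyl-9-[(2E)-5-(trimethylsilyl)pent-2-en-4-yn-1-yl]-2,8-dioxabicyclo[5.2.1]decane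
Conditions: HC≡CSiMe3, Pd(PPh3)4 (5 mol %), CuI (10 mol %), i-Pr2NH, THF, rt
Reagents that add atoms: ethynyltrimethylsilane, C#C[Si](C)(C)C
Why: Sonogashira coupling retains the E geometry, and zerovalent palladium inserts into the vinyl C–I bond far faster than into the secondary C–Br bonds at room temperature.

**Step 15**
Reactants: 17 (1S,3R,4S,6S,7S,9R)-4,6-dibromo-3-ethyl-9-[(2E)-5-(trimethylsilyl)pent-2-en-4-yn-1-yl]-2,8-dioxabicyclo[5.2.1]decane
Product: 18 (1S,3R,4S,6S,7S,9R)-4,6-dibromo-3-ethyl-9-[(2E)-pent-2-en-4-yn-1-yl]-2,8-dioxabicyclo[5.2.1]decane (target)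
Conditions: K2CO3, MeOH, 0 °C
Reagents that add atoms: none
Why: Catalytic methoxide cleaves the alkynyl C–Si bond (protodesilylation) under conditions too mild to eliminate or substitute the secondary bromides.

**Compound list**
1 | (R)-butane-1,2,4-triol | OCC[C@H](CO)O | starting material
2 | [(2R,4R)-2-phenyl-1,3-dioxan-4-yl]methanol | OC[C@H]1CCO[C@@H](c2ccccc2)O1 | intermediate
3 | (2R,4R)-2-phenyl-1,3-dioxane-4-carbaldehyde | O=C[C@H]1CCO[C@@H](c2ccccc2)O1 | intermediate
4 | (1S)-1-[(2R,4R)-2-phenyl-1,3-dioxan-4-yl]but-3-en-1-yl (−)-diisopinocampheylborinate (Ipc groups from (+)-α-pinene) | C=CC[C@H](OB([C@@H]2C[C@@H]3C[C@H]([C@H]2C)C3(C)C)[C@@H]2C[C@@H]3C[C@H]([C@H]2C)C3(C)C)[C@H]1CCO[C@@H](c2ccccc2)O1 | intermediate (not isolated)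
5 | (1S)-1-[(2R,4R)-2-phenyl-1,3-dioxan-4-yl]but-3-en-1-ol | C=CC[C@H](O)[C@H]1CCO[C@@H](c2ccccc2)O1 | intermediate
6 | ethyl 2-ethyl-3-oxobutanoate (racemic) | CCOC(=O)C(CC)C(C)=O | starting material
7 | ethyl 2-diazobutanoate | CCOC(=O)C(=[N+]=[N-])CC | intermediate
8 | ethyl (2R)-2-{[(1S)-1-[(2R,4R)-2-phenyl-1,3-dioxan-4-yl]but-3-en-1-yl]oxy}butanoate | C=CC[C@H](O[C@H](CC)C(=O)OCC)[C@H]1CCO[C@@H](c2ccccc2)O1 | intermediate
9 | (2R)-2-{[(1S)-1-[(2R,4R)-2-phenyl-1,3-dioxan-4-yl]but-3-en-1-yl]oxy}butanal | C=CC[C@H](O[C@H](CC)C=O)[C@H]1CCO[C@@H](c2ccccc2)O1 | intermediate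
10 | (3R,4R)-3-{[(1S)-1-[(2R,4R)-2-phenyl-1,3-dioxan-4-yl]but-3-en-1-yl]oxy}hept-6-en-4-ol | C=CC[C@H](O[C@H](CC)[C@H](O)CC=C)[C@H]1CCO[C@@H](c2ccccc2)O1 | intermediate
11 | (2S,4Z,7R,8R)-8-ethyl-2-[(2R,4R)-2-phenyl-1,3-dioxan-4-yl]-3,6,7,8-tetrahydro-2H-oxocin-7-ol | CC[C@H]1O[C@@H](C/C=C\C[C@H]1O)[C@H]2CCO[C@@H](c3ccccc3)O2 | intermediate
12 | (2R,4R)-4-[(2S,4Z,7S,8R)-7-bromo-8-ethyl-3,6,7,8-tetrahydro-2H-oxocin-2-yl]-2-phenyl-1,3-dioxane | CC[C@H]1O[C@@H](C/C=C\C[C@@H]1Br)[C@H]2CCO[C@@H](c3ccccc3)O2 | intermediate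
13 | (1R)-1-[(2S,4Z,7S,8R)-7-bromo-8-ethyl-3,6,7,8-tetrahydro-2H-oxocin-2-yl]propane-1,3-diol | CC[C@H]1O[C@@H](C/C=C\C[C@@H]1Br)[C@H](O)CCO | intermediate
14 | 2-[(1S,3R,4S,6S,7S,9R)-4,6-dibromo-3-ethyl-2,8-dioxabicyclo[5.2.1]decan-9-yl]ethan-1-ol | OCC[C@H]1O[C@H]2C[C@@H]1O[C@H](CC)[C@@H](Br)C[C@@H]2Br | intermediate
15 | 2-[(1S,3R,4S,6S,7S,9R)-4,6-dibromo-3-ethyl-2,8-dioxabicyclo[5.2.1]decan-9-yl]acetaldehyde | O=CC[C@H]1O[C@H]2C[C@@H]1O[C@H](CC)[C@@H](Br)C[C@@H]2Br | intermediate
16 | (1S,3R,4S,6S,7S,9R)-4,6-dibromo-3-ethyl-9-[(2E)-3-iodoprop-2-en-1-yl]-2,8-dioxabicyclo[5.2.1]decane | I/C=C/C[C@H]1O[C@H]2C[C@@H]1O[C@H](CC)[C@@H](Br)C[C@@H]2Br | intermediate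
17 | (1S,3R,4S,6S,7S,9R)-4,6-dibromo-3-ethyl-9-[(2E)-5-(trimethylsilyl)pent-2-en-4-yn-1-yl]-2,8-dioxabicyclo[5.2.1]decane | C[Si](C)(C)C#C/C=C/C[C@H]1O[C@H]2C[C@@H]1O[C@H](CC)[C@@H](Br)C[C@@H]2Br | intermediate
18 | (1S,3R,4S,6S,7S,9R)-4,6-dibromo-3-ethyl-9-[(2E)-pent-2-en-4-yn-1-yl]-2,8-dioxabicyclo[5.2.1]decane | C#C/C=C/C[C@H]1O[C@H]2C[C@@H]1O[C@H](CC)[C@@H](Br)C[C@@H]2Br | target

**Totals**
Total step count: 15. Longest linear sequence: 14 steps (from 1 through steps 1–3 and 5–15); step 4 is a one-step side branch.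

**Three steps most likely to fail**

Step 5 (the proposed new O–H insertion). The hindered secondary hydroxyl may react slowly, the ethyl carbene may undergo 1,2-hydride shift to ethyl but-2-enoate, and catalyst control over C13 may be modest. The ligand antipode is used if the (R) sense requires it, and the C13 epimers are diastereomers that can be separated. The fallback uses known chemistry, sets out from alcohol 5 and comes back at ester 8. Commercial ethyl (S)-2-hydroxybutanoate is treated with Tf2O and 2,6-lutidine in CH2Cl2 at −78 °C to give ethyl (2S)-2-[(trifluoromethylsulfonyl)oxy]butanoate F1. Alcohol 5 is deprotonated with NaH in THF at 0 °C, and the alkoxide displaces the triflate of F1 at −40 to 0 °C with inversion (Williamson-type SN2 on an α-triflyloxy ester), giving 8 with the (R) configuration at C13.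

Step 8 (ring-closing metathesis to the α,α'-trans oxocene). Dimerisation or olefin isomerisation may win with the free homoallylic alcohol. The fallback sets out from diene alcohol 10 and comes back at bromide 12, so that 11 is skipped and the ring is closed after the bromination. Alcohol 10 is brominated with inversion (CBr4, P(n-C8H17)3, toluene, 70 °C) to (2R,4R)-4-[(1S)-1-{[(3R,4S)-4-bromohept-6-en-3-yl]oxy}but-3-en-1-yl]-2-phenyl-1,3-dioxane F2. F2 is then cyclised with the same RuCl2(=CHPh)(PCy3)(SIMes) catalyst at high dilution to give 12; here a C–Br/C–O gauche arrangement and the absence of a free hydroxyl change the cyclisation substrate.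

Step 9 (invertive bromination at C12 on the oxocene). Elimination or participation of the ring oxygen can lower the yield of the one-pot phosphonium route. The fallback sets out from alcohol 11 and comes back at bromide 12 by a two-stage activation and displacement. Alcohol 11 is converted with ClCH2SO2Cl and 2,6-lutidine (CH2Cl2, 0 °C) into (2S,4Z,7R,8R)-8-ethyl-2-[(2R,4R)-2-phenyl-1,3-dioxan-4-yl]-3,6,7,8-tetrahydro-2H-oxocin-7-yl chloromethanesulfonate F3. The isolated sulfonate is displaced by LiBr in THF/DMF at 40 °C with clean SN2 inversion to give 12.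

**Further compounds**
F1 | step 5 | ethyl (2S)-2-[(trifluoromethylsulfonyl)oxy]butanoate | CC[C@H](OS(=O)(=O)C(F)(F)F)C(=O)OCC
F2 | step 8 | (2R,4R)-4-[(1S)-1-{[(3R,4S)-4-bromohept-6-en-3-yl]oxy}but-3-en-1-yl]-2-phenyl-1,3-dioxane | C=CC[C@H](O[C@H](CC)[C@@H](Br)CC=C)[C@H]1CCO[C@@H](c2ccccc2)O1
F3 | step 9 | (2S,4Z,7R,8R)-8-ethyl-2-[(2R,4R)-2-phenyl-1,3-dioxan-4-yl]-3,6,7,8-tetrahydro-2H-oxocin-7-yl chloromethanesulfonate | CC[C@H]1O[C@@H](C/C=C\C[C@H]1OS(=O)(=O)CCl)[C@H]2CCO[C@@H](c3ccccc3)O2
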